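The target in larch, which is the asked flask followed so far, reads 33.7% at 10.0 min, then falls and reads 24.6% at 60.0 min. I want to know what has happened in the flask by the time those readings go flat.

the same everywhere: substrate 0.20 M
- larch: reagent 0.36 M; transfer agent 0.020 M; initiator 20 mM; temperature 5 °C; the very flask that is asked about, followed so far
- cedar: reagent 0.36 M; transfer agent 0.020 M; initiator 40 mM; temperature −10 °C; run made earlier
- flask: reagent 0.360 M; transfer agent 0.0200 M; initiator 20 mM; temperature 5 °C; time 80 min

| run | time / min | target / % |
|---|---|---|
| larch | 3.00 | 33.4 |
| larch | 10.0 | 33.7 |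
| larch | 20.0 | 25.5 |
| larch | 30.0 | 24.8 |
| larch | 40.0 | 25.1 |
| larch | 50.0 | 24.6 |
| larch | 60.0 | 24.6 |
| cedar | 0.333 | 0.8 |
| cedar | 1.00 | 1.5 |
| cedar | 2.00 | 3.5 |
| cedar | 3.00 | 5.2 |
| cedar | 4.00 | 8.3 |
| cedar | 5.00 | 11.5 |
| cedar | 6.00 | 16.6 |

(each reading ± 0.3 percentage points)

- target, in percent of the substrate first charged, at 80 min
- what to do for the largest gain in target; "none" if nothing gains more than 2 percentage points (autumn / winter / summer / spring / none)
- target present, with what was taken out counted in, in percent of the substrate first charged, after autumn
- target present, with what was taken out counted in, in percent of the substrate first charged, after spring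

- removed target is counted in
- the earlier runs were read with a standard deviation of 0.3 percentage points
- additions bring no volume worth counting

- autumn: at 80 min raise the temperature by 15 K, then wait 80 min
- winter: at 80 min take out 90% of the target then present, then wait 80 min
- summer: at 80 min add reagent, 100% of the amount charged, then wait 80 min
- spring: change nothing and wait 80 min more

I count turnovers. Cedar gains 2 percentage points between 1.00 min and 2.00 min but 5.1 points between 5.00 min and 6.00 min. I read this as a chain held back at first, an induction period. So I set two amounts against each other: the chain starts the initiator can give, two per molecule, and the transfer agent, which I take to end one chain each. Their ratio in larch is 2.00, and I call these starts per transfer agent the radical budget. Above one, my count has the transfer agent go first, and the share of starts left free to carry chains is one minus the inverse of the budget, which in larch is half. Below one, the initiator goes first.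

So I expect the chain in larch to run while initiator lasts, and I take the flat readings as the state after it. That gives about 24.8% at the asked time, and nothing from waiting. A fall to a flat level looks to me like a balance, so I would act on that, though these runs don't tell me whether warming or removal gives more.

The forecast, holding that “reagent exhaustion seems likeliest”, gives 24.8% now, none as best, 24.6% after autumn and 24.7% after spring.

The flask gives 24.6%, 24.6% after spring and 44.4% after autumn, so the best is autumn, gaining 20 points against 16 points for winter.

    initiator → 2 initiating radical (k = 0.00600 s⁻¹, Ea = 87.0 kJ mol⁻¹)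
    substrate + initiating radical → capped initiator + first chain carrier (k = 94000 M⁻¹ s⁻¹, Ea = 12.0 kJ mol⁻¹)
    reagent + first chain carrier → target + second chain carrier (k = 11000 M⁻¹ s⁻¹, Ea = 27.0 kJ mol⁻¹)
    substrate + second chain carrier → by-product + first chain carrier (k = 7400 M⁻¹ s⁻¹, Ea = 17.0 kJ mol⁻¹)
    transfer agent + first chain carrier → side product + idle radical (kL = 2.20 × 10⁵ M⁻¹ s⁻¹, Ea = 29.0 kJ mol⁻¹)
    2 idle radical → ended radicals (k = 5.00 × 10⁶ M⁻¹ s⁻¹, Ea = 9.00 kJ mol⁻¹)
    2 first chain carrier → ended chains A (k = 1.80 × 10⁶ M⁻¹ s⁻¹, Ea = 16.0 kJ mol⁻¹)
    2 second chain carrier → ended chains B (k = 8.30 × 10⁷ M⁻¹ s⁻¹, Ea = 11.0 kJ mol⁻¹)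
    target ⇌ isomer of the product (K = 2.40, k = 0.00340 s⁻¹, Ea = 83.0 kJ mol⁻¹, ΔH = −45.0 kJ mol⁻¹)
    (constants at 5 °C)

The chain ran early, with half the turnover of substrate with second chain carrier done by 2.91 min and >99.9% of it by 40.0 min. Target to isomer of the product ran later, half its turnover done by 6.25 min, with a relaxation half-life of 2.40 min, short against 80 min. At 80 min the flask holds transfer agent 0%, initiator 0% and reagent 54%, with target 24.6% beside isomer of the product 59.1%, and the equilibrium constant of that step is 2.4.

A neighbour flask, the same but with 0.080 M of transfer agent, has a budget of 0.500, below one, so the initiator should go first and leave 50.0% of the transfer agent. Computed, it keeps transfer agent 50% and substrate 73.9%, and its target is 1.80%.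

The earlier runs and the new flask were generated by integration with constants of no real substance, noise included.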